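**Assumption:** the target has no stereocentres (it is achiral), so "single enantiomer" is taken to mean the single geometric isomer in the SMILES: central acid olefin Z, the other three olefins E. Numbered compounds are substrates, intermediates and fragment starting materials; simple reagents that deliver atoms are listed with SMILES in each step.

## Retrosynthetic overview

1. Target 19 ⇐ fluoride cleavage of the 2-(trimethylsilyl)ethyl (TMSE) ester 18 ⇐ E-selective Wittig of aldehyde 16 with ylide 17 (terminal E-enoate).
2. 16 ⇐ acetal 15 ⇐ **new step:** CuH/Ni α-selective syn-hydroalkylation of ynoate 12 with iodo-acetal 14, which forms the C–C bond at the acid α-carbon and sets the Z acid olefin.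
3. 12 ⇐ terminal alkyne 10 (carboxylation, esterification) ⇐ Cu-catalysed coupling of allylic chloride 7 with 3-furylmethylmagnesium chloride.
4. 7 ⇐ (E,E)-farnesol by terminal bromohydrin/epoxide, periodate cleavage and Ohira–Bestmann homologation; both E-trisubstituted olefins are bought, not made.
5. No ring is formed; the furan comes from 3-furanmethanol.

## Route

**Step 1**
Reactants: 1, (2E,6E)-farnesol
Product: 2, (2E,6E)-farnesyl acetate
Conditions: Ac2O, pyridine, DMAP (cat.), CH2Cl2, 0 °C→rt
Reagents that add atoms: acetic anhydride, CC(=O)OC(C)=O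
Why: Standard DMAP-catalysed acylation; the acetate deactivates the 2,3-olefin for step 2.

**Step 2**
Reactants: 2, (2E,6E)-farnesyl acetate
Product: 3, (2E,6E)-10-bromo-11-hydroxy-3,7,11-trimethyldodeca-2,6-dien-1-yl acetate (racemic)
Conditions: NBS (1.1 equiv), THF/H2O, 0 °C
Reagents that add atoms: N-bromosuccinimide, O=C1CCC(=O)N1Br; water, O
Why: van Tamelen terminal-selective Markovnikov bromohydrin formation (the coiled polyene exposes the terminal olefin); the racemic C10 centre is destroyed in step 4.

**Step 3**
Reactants: 3, bromohydrin acetate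
Product: 4, (2E,6E)-10,11-epoxy-3,7,11-trimethyldodeca-2,6-dien-1-ol (racemic)
Conditions: K2CO3, MeOH, rt
Reagents that add atoms: none
Why: Intramolecular Williamson closure of the bromohydrin with concurrent acetate methanolysis.

**Step 4**
Reactants: 4, 10,11-epoxyfarnesol
Product: 5, (4E,8E)-10-hydroxy-4,8-dimethyldeca-4,8-dienal
Conditions: H5IO6, THF/Et2O, 0 °C
Reagents that add atoms: none retained in 5 (periodic acid, OI(=O)(O)(O)(O)O, is the oxidant; acetone is lost)
Why: Periodic acid opens the epoxide and cleaves the resulting glycol (Malaprade-type cleavage) without touching the trisubstituted olefins or the allylic alcohol.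

**Step 5**
Reactants: 5, hydroxy-aldehyde
Product: 6, (2E,6E)-3,7-dimethylundeca-2,6-dien-10-yn-1-ol
Conditions: MeC(O)C(N2)P(O)(OMe)2, K2CO3, MeOH, 0 °C→rt
Reagents that add atoms: Ohira–Bestmann reagent, CC(=O)C(=[N+]=[N-])P(=O)(OC)OC (delivers the terminal alkyne carbon)
Why: Seyferth–Gilbert/Ohira–Bestmann homologation of an aliphatic aldehyde; it tolerates the free alcohol.

**Step 6**
Reactants: 6, hydroxy-enyne
Product: 7, (5E,9E)-11-chloro-5,9-dimethylundeca-5,9-dien-1-yne
Conditions: MsCl, s-collidine, LiCl, DMF, 0 °C
Reagents that add atoms: lithium chloride, [Li+].[Cl-]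
Why: Collington–Meyers chlorination (in situ mesylate, SN2 by chloride) gives the primary allylic chloride without transposition or E/Z loss.

**Step 7**
Reactants: 8, 3-furanmethanol
Product: 9, 3-(chloromethyl)furan
Conditions: MsCl, s-collidine, LiCl, DMF, 0 °C (used as a THF solution)
Reagents that add atoms: lithium chloride, [Li+].[Cl-]
Why: Same mild mesylate/chloride displacement, which avoids acid that would degrade the furan.

**Step 8**
Reactants: 7, allylic chloride; 9, 3-(chloromethyl)furan
Product: 10, 3-[(3E,7E)-4,8-dimethyldodeca-3,7-dien-11-yn-1-yl]furan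
Conditions: 9, Mg, THF → 3-furylCH2MgCl (2.5 equiv); then 7, Li2CuCl4 (5 mol%), THF, −20→0 °C
Reagents that add atoms: none (Mg and Cu are not retained)
Why: Cu-catalysed Grignard/primary allylic chloride coupling (Kochi-type, as used for dendrolasin-type furans) is α-selective with retention of the E-olefin; the extra Grignard absorbs the alkyne C–H, and the resulting acetylide is a non-transferable ligand on copper at this temperature.

**Step 9**
Reactants: 10, furyl dienyne
Product: 11, (6E,10E)-13-(furan-3-yl)-6,10-dimethyltrideca-6,10-dien-2-ynoic acid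
Conditions: n-BuLi (1.05 equiv), THF, −78 °C; CO2; citric acid workup
Reagents that add atoms: carbon dioxide, O=C=O
Why: Selective deprotonation of the terminal alkyne (the furan α-H is untouched at −78 °C) and carboxylation of the lithium acetylide.

**Step 10**
Reactants: 11, ynoic acid
Product: 12, 2-(trimethylsilyl)ethyl (6E,10E)-13-(furan-3-yl)-6,10-dimethyltrideca-6,10-dien-2-ynoate
Conditions: Me3SiCH2CH2OH, DCC, DMAP (cat.), CH2Cl2, 0 °C
Reagents that add atoms: 2-(trimethylsilyl)ethanol, C[Si](C)(C)CCO
Why: Steglich esterification installs a fluoride-labile ester that is orthogonal to the methyl ester introduced later.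

**Step 11**
Reactants: 13, 3-bromo-1,1-dimethoxypropane
Product: 14, 3-iodo-1,1-dimethoxypropane
Conditions: NaI, NaHCO3, acetone, reflux
Reagents that add atoms: sodium iodide, [Na+].[I-]
Why: Finkelstein exchange gives the primary iodide needed for radical activation at nickel.

**Step 12 (proposed new step)**
Reactants: 12, TMSE ynoate; 14, 3-iodo-1,1-dimethoxypropane (1.5 equiv)
Product: 15, 2-(trimethylsilyl)ethyl (2Z,6E,10E)-2-(3,3-dimethoxypropyl)-13-(furan-3-yl)-6,10-dimethyltrideca-2,6,10-trienoate
Conditions: (SIPr)CuCl (10 mol%), NiI2/4,4′,4″-tBu3-terpyridine (5 mol%), (EtO)2MeSiH (1.2 equiv, slow addition), LiOt-Bu (1.3 equiv), THF, −20 °C, no proton source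
Reagents that add atoms: none beyond the reactants (the silane delivers only H)
Why: Proposed new method: CuH/Ni dual-catalytic α-selective syn-hydroalkylation of a 2-alkynoate with an unactivated primary alkyl iodide. (NHC)Cu–H adds syn across the polarised ynoate (hydride to the β-carbon, Cu to the α-carbon), and the resulting α-cuprio-enoate/copper allenolate hands its alkenyl group to a terpyridine–Ni centre that has captured the primary alkyl radical from 14 by iodine abstraction. C(sp2)–C(sp3) reductive elimination then occurs with retention, and an allenolate would likewise be attacked on the face syn to the β-H and anti to the β-chain, so the new CH2 ends up cis to H and the ester cis to the chain (2Z). The closest known reaction types are the CuH-catalysed Z-selective semireduction of ynoates (same α-cuprio intermediate, protonated with retention) and the Cu/Ni dual-catalysed anti-Markovnikov hydroalkylation of terminal alkynes with alkyl iodides. The trisubstituted enoate product, furan, acetal and TMSE ester are inert to NHC–CuH at −20 °C without a proton source.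

**Step 13**
Reactants: 15, acetal
Product: 16, 2-(trimethylsilyl)ethyl (2Z,6E,10E)-13-(furan-3-yl)-6,10-dimethyl-2-(3-oxopropyl)trideca-2,6,10-trienoate
Conditions: PPTS (cat.), acetone/H2O (9:1), 45 °C
Reagents that add atoms: water, O
Why: Mild acid hydrolysis of a dimethyl acetal; the 3-alkylfuran, TMSE ester and Z-enoate tolerate PPTS.

**Step 14**
Reactants: 16, aldehyde; 17, methyl 2-(triphenyl-λ5-phosphanylidene)propanoate (1.5 equiv)
Product: 18, 1-methyl 6-[2-(trimethylsilyl)ethyl] diester, i.e. 2-(trimethylsilyl)ethyl (2Z,6E,10E)-13-(furan-3-yl)-2-[(3E)-5-methoxy-4-methyl-5-oxopent-3-en-1-yl]-6,10-dimethyltrideca-2,6,10-trienoate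
Conditions: CH2Cl2, rt→40 °C
Reagents that add atoms: none beyond reactant 17
Why: Wittig olefination with an α-methyl stabilised ylide gives the E-2-methyl-2-enoate (typically >95:5 E) under non-basic conditions that leave the Z-enoate untouched.

**Step 15**
Reactants: 18, TMSE/methyl diester
Product: 19, Furospongin-4, (2Z,6E,10E)-13-(furan-3-yl)-2-[(3E)-5-methoxy-4-methyl-5-oxopent-3-en-1-yl]-6,10-dimethyltrideca-2,6,10-trienoic acid
Conditions: TBAF, THF, 0 °C→rt; pH 4 citrate workup
Reagents that add atoms: none
Why: Fluoride-induced β-elimination (loss of Me3SiF and ethylene) frees the acid selectively; the methyl ester, furan and all four olefin geometries are unaffected.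

## Compound list

1 | (2E,6E)-farnesol | CC(C)=CCC/C(C)=C/CC/C(C)=C/CO | starting material
2 | (2E,6E)-farnesyl acetate | CC(C)=CCC/C(C)=C/CC/C(C)=C/COC(C)=O | intermediate
3 | (2E,6E)-10-bromo-11-hydroxy-3,7,11-trimethyldodeca-2,6-dien-1-yl acetate (racemic) | CC(C)(O)C(Br)CC/C(C)=C/CC/C(C)=C/COC(C)=O | intermediate
4 | (2E,6E)-10,11-epoxyfarnesol (racemic) | CC1(C)OC1CC/C(C)=C/CC/C(C)=C/CO | intermediate
5 | (4E,8E)-10-hydroxy-4,8-dimethyldeca-4,8-dienal | O=CCC/C(C)=C/CC/C(C)=C/CO | intermediate
6 | (2E,6E)-3,7-dimethylundeca-2,6-dien-10-yn-1-ol | C#CCC/C(C)=C/CC/C(C)=C/CO | intermediate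
7 | (5E,9E)-11-chloro-5,9-dimethylundeca-5,9-dien-1-yne | C#CCC/C(C)=C/CC/C(C)=C/CCl | intermediate
8 | 3-furanmethanol | OCc1ccoc1 | starting material
9 | 3-(chloromethyl)furan | ClCc1ccoc1 | intermediate
10 | 3-[(3E,7E)-4,8-dimethyldodeca-3,7-dien-11-yn-1-yl]furan | C#CCC/C(C)=C/CC/C(C)=C/CCc1ccoc1 | intermediate
11 | (6E,10E)-13-(furan-3-yl)-6,10-dimethyltrideca-6,10-dien-2-ynoic acid | OC(=O)C#CCC/C(C)=C/CC/C(C)=C/CCc1ccoc1 | intermediate
12 | 2-(trimethylsilyl)ethyl ester of 11 | C[Si](C)(C)CCOC(=O)C#CCC/C(C)=C/CC/C(C)=C/CCc1ccoc1 | intermediate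
13 | 3-bromo-1,1-dimethoxypropane | COC(OC)CCBr | starting material
14 | 3-iodo-1,1-dimethoxypropane | COC(OC)CCI | intermediate
15 | 2-(trimethylsilyl)ethyl (2Z,6E,10E)-2-(3,3-dimethoxypropyl)-13-(furan-3-yl)-6,10-dimethyltrideca-2,6,10-trienoate | COC(OC)CC/C(=C/CC/C(C)=C/CC/C(C)=C/CCc1ccoc1)C(=O)OCC[Si](C)(C)C | intermediate
16 | 2-(trimethylsilyl)ethyl (2Z,6E,10E)-13-(furan-3-yl)-6,10-dimethyl-2-(3-oxopropyl)trideca-2,6,10-trienoate | O=CCC/C(=C/CC/C(C)=C/CC/C(C)=C/CCc1ccoc1)C(=O)OCC[Si](C)(C)C | intermediate
17 | methyl 2-(triphenyl-λ5-phosphanylidene)propanoate | COC(=O)C(C)=P(c1ccccc1)(c1ccccc1)c1ccccc1 | starting material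
18 | TMSE ester of Furospongin-4 | COC(=O)/C(C)=C/CC/C(=C/CC/C(C)=C/CC/C(C)=C/CCc1ccoc1)C(=O)OCC[Si](C)(C)C | intermediate
19 | Furospongin-4 | COC(=O)/C(C)=C/CC/C(=C/CC/C(C)=C/CC/C(C)=C/CCc1ccoc1)C(=O)O | target

## Summary

Total steps: 15. Longest linear sequence: 13 steps (1 → 19 through steps 1–6, 8–10, 12–15).

Steps most likely to fail, each with a fallback:

1. **Step 12 (proposed new hydroalkylation).** Risks are Z/E erosion through the allenolate, semireduction of the ynoate, and reduction of the iodide. Fallback (known chemistry, same intermediates 12 and 14): Pd(PPh3)4/Bu3SnH syn-hydrostannation of 12 (α-stannyl, Sn cis to the β-H), I2 iododestannylation, then Pd-catalysed Negishi coupling with IZn(CH2)2CH(OMe)2 made from 14 (Zn, LiCl). All three steps proceed with retention and give 15.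
2. **Step 2 (terminal-selective bromohydrin).** Risks are modest regioselectivity and yield. Fallback: drop the farnesol degradation and assemble the same E,E-dienyne as C10 + C3 from geranyl acetate. This uses SeO2/t-BuOOH E-selective allylic oxidation at C8, C8-OH protection and furan installation at C1, then C8 bromide and alkylation with lithiated 1-(trimethylsilyl)propyne, followed by desilylation to 10.
3. **Step 8 (Cu-catalysed furylmethyl Grignard coupling next to a free alkyne).** Risks are acetylide side-coupling, SN2′ substitution and Wurtz products. Fallback: reverse to a stabilised nucleophile by alkylating the anion of 3-[(phenylsulfonyl)methyl]furan (from 9 and PhSO2Na) with 7, then reductive desulfonylation (Na/Hg or Mg/MeOH) to 10.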